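The route builds ring D of the naphthalene (C1'–C4') de novo, so the hindered diaryl ketone at the future spiro carbon C3 never has to be made by acylation. A gold-catalysed benzannulation joins an ortho-alkynylbenzaldehyde, in which a diarylalkyne already links ring A to ring E, with (triisopropylsilyloxy)ethyne. In one operation it forms the C1'–C2' and C3'–C4' bonds, places oxygen on C2' and hydrogen on C3' and C4', and turns the alkyne carbon next to ring A into the C3 ketone. The step exploits the 1-acyl-2-oxy-3,4-unsubstituted pattern of ring D. Lactam formation, debenzylation and an enantioselective spiroketalisation then close rings B and C.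

Key step: step 8

Labels: lactam carbonyl C1, N2, spiro carbon C3; ring A = C3a to C7a with OMe on C4; naphthalene carbons are primed (C1' on C3, C2'–OH, C6'–CH3, C8'–O); ring B = lactam, ring C = five-membered ether ring, ring D = C1' to C4', ring E = C5' to C8'.

Assumption: methyl 2-amino-3-methoxybenzoate, 3-phenylisoxazole and 2-[(tert-butyldimethylsilyl)oxy]ethan-1-amine are taken as purchasable, and the sense of induction of the chiral acid in step 11 is to be assigned on the first run.

Design notes:
- The iodine of ring E is placed by directed lithiation, because the phenol has three activated positions for electrophilic iodination.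
- The peri oxygen is a benzyl ether, not an acetal, since acetals ortho to an alkyne migrate under π-acid catalysis. It is removed under neutral conditions only after the lactam is in place, so ring C closes only when the chiral acid is present.
- The ring A carboxyl stays a methyl ester, the alkyl group least prone to dealkylative isocoumarin formation.
- The side-chain hydroxyl is silylated so that it cannot form the competing oxazolidine N,O-ketal.

Step 1
Reactants: 1 3-hydroxy-5-methylbenzaldehyde
Product: 2 3-(benzyloxy)-5-methylbenzaldehyde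
Conditions: BnBr, K2CO3, DMF, rt
Reagents that add atoms: benzyl bromide, BrCc1ccccc1
Why: Williamson etherification of the only acidic site should be clean, as the aldehyde has no enolisable position.

Step 2
Reactants: 2 3-(benzyloxy)-5-methylbenzaldehyde
Product: 5 3-(benzyloxy)-2-iodo-5-methylbenzaldehyde, via lithium α-amino alkoxide 3 (not isolated), via C2-lithiated alkoxide 4 (not isolated)
Conditions: LiN(Me)CH2CH2NMe2 (from the diamine and n-BuLi), THF, −20 °C; n-BuLi, −20 °C; I2, THF, −78 °C → rt; H2O
Reagents that add atoms: iodine, II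
Why: Directed ortho-metalation, in which the aldehyde is masked in the flask as its α-amino alkoxide and this group together with the benzyloxy oxygen should direct n-BuLi to the one ring carbon between them, so that iodinolysis and hydrolytic work-up return the aldehyde with iodine at the required position.

Step 3
Reactants: 6 methyl 2-amino-3-methoxybenzoate
Product: 8 methyl 2-iodo-3-methoxybenzoate, via arenediazonium tosylate 7 (not isolated)
Conditions: NaNO2, p-TsOH·H2O, KI, MeCN/H2O, 10 °C → rt
Reagents that add atoms: potassium iodide, [K+].[I-]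
Why: Sandmeyer-type iododediazoniation, in which iodide displaces dinitrogen from the diazonium salt without copper and the ester and ether are inert.

Step 4
Reactants: 8 methyl 2-iodo-3-methoxybenzoate; 9 ethynyltrimethylsilane
Product: 10 methyl 3-methoxy-2-[(trimethylsilyl)ethynyl]benzoate
Conditions: PdCl2(PPh3)2 (cat.), CuI (cat.), Et3N, THF, 50 °C
Reagents that add atoms: none
Why: Sonogashira coupling of an aryl iodide should tolerate the two ortho substituents because the linear alkyne adds little strain at the reacting carbon.

Step 5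
Reactants: 10 methyl 3-methoxy-2-[(trimethylsilyl)ethynyl]benzoate
Product: 11 methyl 2-ethynyl-3-methoxybenzoate
Conditions: K2CO3 (cat.), MeOH, 0 °C
Reagents that add atoms: none
Why: Methoxide-catalysed protodesilylation of the alkynyl–silicon bond is fast at 0 °C and cannot alter a methyl ester in methanol.

Step 6
Reactants: 11 methyl 2-ethynyl-3-methoxybenzoate; 5 3-(benzyloxy)-2-iodo-5-methylbenzaldehyde
Product: 12 methyl 2-{[2-(benzyloxy)-6-formyl-4-methylphenyl]ethynyl}-3-methoxybenzoate
Conditions: PdCl2(PPh3)2 (cat.), CuI (cat.), Et3N, THF, degassed, slow addition of 11, rt → 45 °C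
Reagents that add atoms: none
Why: Second Sonogashira coupling, in which the iodide is activated by its ortho formyl group and degassing with slow addition of the alkyne should suppress Glaser homocoupling.

Step 7
Reactants: 13 3-phenylisoxazole
Product: 16 (triisopropylsilyloxy)ethyne, via 5-lithio-3-phenylisoxazole 14 (not isolated), via lithium ethynolate 15 (not isolated)
Conditions: LiN(i-Pr)2, THF, −78 → −30 °C; i-Pr3SiOTf, −78 → 0 °C; pentane, filtration through basic alumina
Reagents that add atoms: triisopropylsilyl trifluoromethanesulfonate, CC(C)[Si](C(C)C)(C(C)C)OS(=O)(=O)C(F)(F)F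
Why: Base-induced fragmentation of a 5-metalated 3-substituted isoxazole into a nitrile and an ynolate, followed by O-silylation of the ynolate with the bulky silyl triflate, is the established entry to triisopropylsilyl ynol ethers, and the unsubstituted 4-position here should release the parent ethynolate.

Step 8
Reactants: 12 methyl 2-{[2-(benzyloxy)-6-formyl-4-methylphenyl]ethynyl}-3-methoxybenzoate; 16 (triisopropylsilyloxy)ethyne
Product: 18 methyl 2-[8-(benzyloxy)-6-methyl-2-(triisopropylsilyloxy)-1-naphthoyl]-3-methoxybenzoate, via benzopyrylium aurate 17 (not isolated)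
Conditions: AuCl3 (5 mol %), 2,6-di-tert-butyl-4-methylpyridine (10 mol %), 4 Å MS, ClCH2CH2Cl, 0 °C; then 16 (2 equiv) added slowly, 0 °C → rt
Reagents that add atoms: none
Why: Proposed new method: AuCl3 (trivalent gold) activates the alkyne of 12 and the aldehyde oxygen closes onto the alkyne carbon that carries ring A (6-endo-dig) to give the benzopyrylium aurate 17; the electron-rich CH terminus of 16 then attacks the former aldehyde carbon and the resulting O-silyl ketenium carbon is captured by the gold-bearing carbon, so ring D closes by a stepwise formal [4+2] cycloaddition (six-membered, endo at the digonal ketenium carbon). Scission of the C–O bridge of the bicyclic adduct aromatises ring D, returns the catalyst and leaves the pyrylium oxygen as the diaryl ketone on C1'. The closest known reaction type is the AuCl3- or Cu(OTf)2-catalysed benzannulation of ortho-alkynylbenzaldehydes with simple alkynes to 1-acylnaphthalenes, and silyloxyalkynes are established π-nucleophiles in Lewis-acid-promoted cycloadditions, but their use as the two-carbon partner of a benzopyrylium is not established. No stereocentre is formed. The step needs regiocontrol (oxygen on C2', not C3'), secured by the polarisation of the ynol ether, whose CH carbon alone is nucleophilic, and chemoselectivity for the aldehyde over the ester, methoxy and benzyloxy oxygens that also flank the alkyne, which should follow because only the aldehyde-derived oxonium is electrophilic enough to be trapped while the others revert; forming 17 before the slow addition of 16 at low temperature, with a hindered pyridine as proton scavenger, should keep 16 from adding to the free aldehyde or being hydrolysed.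

Step 9
Reactants: 18 methyl 2-[8-(benzyloxy)-6-methyl-2-(triisopropylsilyloxy)-1-naphthoyl]-3-methoxybenzoate; 19 2-[(tert-butyldimethylsilyl)oxy]ethan-1-amine
Product: 21 racemic 3-[8-(benzyloxy)-6-methyl-2-(triisopropylsilyloxy)naphthalen-1-yl]-2-{2-[(tert-butyldimethylsilyl)oxy]ethyl}-3-hydroxy-4-methoxyisoindolin-1-one, via keto amide 20 (not isolated)
Conditions: 19 (3 equiv), i-PrMgCl (3 equiv), THF, −20 °C → rt; aq. NH4Cl
Reagents that add atoms: none
Why: Bodroux-type aminolysis of the methyl ester by the chloromagnesium amide, after which the amide nitrogen adds to the neighbouring ketone (ring–chain tautomerism of 2-aroylbenzamides, either tautomer serving later), gives the hydroxylactam whose hemiaminal centre C3 is formed racemic and is erased in step 11, while the benzylated peri oxygen cannot yet close ring C.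

Step 10
Reactants: 21 racemic 3-[8-(benzyloxy)-6-methyl-2-(triisopropylsilyloxy)naphthalen-1-yl]-2-{2-[(tert-butyldimethylsilyl)oxy]ethyl}-3-hydroxy-4-methoxyisoindolin-1-one
Product: 22 racemic 2-{2-[(tert-butyldimethylsilyl)oxy]ethyl}-3-hydroxy-3-[8-hydroxy-6-methyl-2-(triisopropylsilyloxy)naphthalen-1-yl]-4-methoxyisoindolin-1-one
Conditions: H2 (1 atm), Pd/C, NaHCO3, EtOAc, rt; filtered and used crude at once
Reagents that add atoms: none
Why: Hydrogenolysis of the aryl benzyl ether over Pd/C is neutral, so both silyl ethers and the tertiary hemiaminal should survive, and the bicarbonate buffer should keep the freed peri phenol from closing onto C3 before the chiral catalyst is present.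

Step 11
Reactants: 22 racemic 2-{2-[(tert-butyldimethylsilyl)oxy]ethyl}-3-hydroxy-3-[8-hydroxy-6-methyl-2-(triisopropylsilyloxy)naphthalen-1-yl]-4-methoxyisoindolin-1-one
Product: 24 (S)-2-{2-[(tert-butyldimethylsilyl)oxy]ethyl}-7-methoxy-7'-methyl-3'-(triisopropylsilyloxy)spiro[isoindoline-1,2'-naphtho[1,8-bc]furan]-3-one, via N-acyliminium phosphate ion pair 23 (not isolated)
Conditions: 3,3'-bis(2,4,6-triisopropylphenyl)-1,1'-binaphthyl-2,2'-diyl hydrogen phosphate (10 mol %) of the handedness that delivers (S)-24, 4 Å MS, toluene, −40 °C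
Reagents that add atoms: none
Why: Chiral Brønsted acid catalysis (asymmetric N,O-ketalisation through an N-acyliminium ion), in which the acid ionises the hemiaminal to the planar cation and the phosphate, ion-paired with the iminium and hydrogen-bonded to the peri hydroxyl, should deliver the oxygen to one face in a 5-exo-trig closure of ring C, so the C3 configuration is set by the catalyst under kinetic control at low temperature; the descriptor is S here only because O–Si outranks O–CH3, the spatial arrangement being that of the (R)-target.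

Step 12
Reactants: 24 (S)-2-{2-[(tert-butyldimethylsilyl)oxy]ethyl}-7-methoxy-7'-methyl-3'-(triisopropylsilyloxy)spiro[isoindoline-1,2'-naphtho[1,8-bc]furan]-3-one
Product: 25 (R)-3'-hydroxy-2-(2-hydroxyethyl)-7-methoxy-7'-methylspiro[isoindoline-1,2'-naphtho[1,8-bc]furan]-3-one (CNP0434366.1)
Conditions: Bu4NF, AcOH (1:1), THF, 0 °C → rt
Reagents that add atoms: none
Why: Fluoride-mediated cleavage of the aryl triisopropylsilyl and the primary tert-butyldimethylsilyl ether in one operation, buffered with acetic acid so that the freed C2' naphthol stays protonated, should avoid base-induced opening of the N,O-ketal and involves no acid strong enough to ionise it, so the C3 configuration should be kept.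

Compound list
1 | 3-hydroxy-5-methylbenzaldehyde | Cc1cc(O)cc(C=O)c1 | starting material
2 | 3-(benzyloxy)-5-methylbenzaldehyde | Cc1cc(OCc2ccccc2)cc(C=O)c1 | intermediate
3 | lithium [3-(benzyloxy)-5-methylphenyl]{[2-(dimethylamino)ethyl](methyl)amino}methanolate | Cc1cc(OCc2ccccc2)cc(C(O[Li])N(C)CCN(C)C)c1 | intermediate
4 | C2-lithiated derivative of 3 | Cc1cc(OCc2ccccc2)c([Li])c(C(O[Li])N(C)CCN(C)C)c1 | intermediate
5 | 3-(benzyloxy)-2-iodo-5-methylbenzaldehyde | Cc1cc(OCc2ccccc2)c(I)c(C=O)c1 | intermediate
6 | methyl 2-amino-3-methoxybenzoate | COC(=O)c1cccc(OC)c1N | starting material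
7 | 2-methoxy-6-(methoxycarbonyl)benzenediazonium 4-methylbenzenesulfonate | COC(=O)c1cccc(OC)c1[N+]#N.Cc1ccc(cc1)S(=O)(=O)[O-] | intermediate
8 | methyl 2-iodo-3-methoxybenzoate | COC(=O)c1cccc(OC)c1I | intermediate
9 | ethynyltrimethylsilane | C#C[Si](C)(C)C | starting material
10 | methyl 3-methoxy-2-[(trimethylsilyl)ethynyl]benzoate | COC(=O)c1cccc(OC)c1C#C[Si](C)(C)C | intermediate
11 | methyl 2-ethynyl-3-methoxybenzoate | COC(=O)c1cccc(OC)c1C#C | intermediate
12 | methyl 2-{[2-(benzyloxy)-6-formyl-4-methylphenyl]ethynyl}-3-methoxybenzoate | COC(=O)c1cccc(OC)c1C#Cc1c(C=O)cc(C)cc1OCc1ccccc1 | intermediate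
13 | 3-phenylisoxazole | c1cc(-c2ccccc2)no1 | starting material
14 | 5-lithio-3-phenylisoxazole | [Li]c1cc(-c2ccccc2)no1 | intermediate
15 | lithium ethynolate | [Li]OC#C | intermediate
16 | (triisopropylsilyloxy)ethyne | C#CO[Si](C(C)C)(C(C)C)C(C)C | intermediate
17 | trichloro{5-(benzyloxy)-3-[2-methoxy-6-(methoxycarbonyl)phenyl]-7-methyl-2-benzopyrylium-4-yl}aurate (zwitterion) | COC(=O)c1cccc(OC)c1-c1[o+]cc2cc(C)cc(OCc3ccccc3)c2c1[Au-](Cl)(Cl)Cl | intermediate
18 | methyl 2-[8-(benzyloxy)-6-methyl-2-(triisopropylsilyloxy)-1-naphthoyl]-3-methoxybenzoate | COC(=O)c1cccc(OC)c1C(=O)c1c(O[Si](C(C)C)(C(C)C)C(C)C)ccc2cc(C)cc(OCc3ccccc3)c12 | intermediate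
19 | 2-[(tert-butyldimethylsilyl)oxy]ethan-1-amine | NCCO[Si](C)(C)C(C)(C)C | starting material
20 | 2-[8-(benzyloxy)-6-methyl-2-(triisopropylsilyloxy)-1-naphthoyl]-N-{2-[(tert-butyldimethylsilyl)oxy]ethyl}-3-methoxybenzamide | COc1cccc(C(=O)NCCO[Si](C)(C)C(C)(C)C)c1C(=O)c1c(O[Si](C(C)C)(C(C)C)C(C)C)ccc2cc(C)cc(OCc3ccccc3)c12 | intermediate
21 | racemic 3-[8-(benzyloxy)-6-methyl-2-(triisopropylsilyloxy)naphthalen-1-yl]-2-{2-[(tert-butyldimethylsilyl)oxy]ethyl}-3-hydroxy-4-methoxyisoindolin-1-one | COc1cccc2c1C(O)(c1c(O[Si](C(C)C)(C(C)C)C(C)C)ccc3cc(C)cc(OCc4ccccc4)c13)N(CCO[Si](C)(C)C(C)(C)C)C2=O | intermediate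
22 | racemic 2-{2-[(tert-butyldimethylsilyl)oxy]ethyl}-3-hydroxy-3-[8-hydroxy-6-methyl-2-(triisopropylsilyloxy)naphthalen-1-yl]-4-methoxyisoindolin-1-one | COc1cccc2c1C(O)(c1c(O[Si](C(C)C)(C(C)C)C(C)C)ccc3cc(C)cc(O)c13)N(CCO[Si](C)(C)C(C)(C)C)C2=O | intermediate
23 | N-acyliminium ion of 22 paired with the phosphate of the catalyst (axial configuration not encoded) | COc1cccc2c1C(c1c(O[Si](C(C)C)(C(C)C)C(C)C)ccc3cc(C)cc(O)c13)=[N+](CCO[Si](C)(C)C(C)(C)C)C2=O.CC(C)c1cc(C(C)C)c(-c2cc3ccccc3c3c2OP(=O)([O-])Oc2c(-c4c(C(C)C)cc(C(C)C)cc4C(C)C)cc4ccccc4c2-3)c(C(C)C)c1 | intermediate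
24 | (S)-2-{2-[(tert-butyldimethylsilyl)oxy]ethyl}-7-methoxy-7'-methyl-3'-(triisopropylsilyloxy)spiro[isoindoline-1,2'-naphtho[1,8-bc]furan]-3-one | COc1cccc2c1[C@@]1(Oc3cc(C)cc4ccc(O[Si](C(C)C)(C(C)C)C(C)C)c1c34)N(CCO[Si](C)(C)C(C)(C)C)C2=O | intermediate
25 | (R)-3'-hydroxy-2-(2-hydroxyethyl)-7-methoxy-7'-methylspiro[isoindoline-1,2'-naphtho[1,8-bc]furan]-3-one | COc1cccc2c1[C@@]1(Oc3cc(C)cc4ccc(O)c1c34)N(CCO)C2=O | target

Total step count: 12
Longest linear sequence: 9 steps (steps 3, 4, 5, 6, 8, 9, 10, 11, 12)

Steps most likely to fail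

Step 8. The ynol ether may be consumed before it meets the benzopyrylium, by proton- or Lewis-acid-triggered hydrolysis or oligomerisation, or by direct addition to the free aldehyde. The alkyne of 12 may also cyclise through a neighbouring ester or ether oxygen instead of the aldehyde. Fallback, from 12 back to 18: 12 would be annulated with acetaldehyde as the enol partner (AuBr3, 1,4-dioxane, about 100 °C, sealed vessel), the known gold-catalysed benzannulation of ortho-alkynylbenzaldehydes with enolisable carbonyl compounds that ends with loss of water, to give methyl 2-[8-(benzyloxy)-6-methyl-1-naphthoyl]-3-methoxybenzoate F1. The C2' oxygen would then be introduced by ketone-directed palladium-catalysed ortho C–H hydroxylation (Pd(OCOCF3)2, divalent palladium, with PhI(OCOCF3)2 in ClCH2CH2Cl at 80 °C, hydrolytic work-up). C2' is the only C–H ortho to the ketone in either aryl ring, so this should give methyl 2-[8-(benzyloxy)-2-hydroxy-6-methyl-1-naphthoyl]-3-methoxybenzoate F2. Silylation (i-Pr3SiOTf, 2,6-lutidine, CH2Cl2) would return to 18.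

Step 11. Enantiopurity may be lost through ring closure that is not mediated by the catalyst (on the way from step 10, or as a background reaction) or through reversible ionisation of the product N,O-ketal in the presence of the acid. Fallback, from 22 back to 24: 22 would be closed without stereocontrol by an achiral acid (diphenyl phosphate, CH2Cl2, 0 °C) to racemic 2-{2-[(tert-butyldimethylsilyl)oxy]ethyl}-7-methoxy-7'-methyl-3'-(triisopropylsilyloxy)spiro[isoindoline-1,2'-naphtho[1,8-bc]furan]-3-one F3. The enantiomers would be separated by preparative chromatography on a chiral stationary phase (amylose tris(3,5-dimethylphenylcarbamate), supercritical CO2/methanol), giving 24 and its (R)-enantiomer F4, which is set aside.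

Step 7. The fragmentation of the lithiated isoxazole may be incomplete, the ynolate may be silylated on carbon or protonated to ketene, and the volatile, acid-sensitive ynol ether may be lost on isolation. Fallback, from 9 back to 16: 9 would be deprotonated with LiN(SiMe3)2 and oxidised with lithium tert-butyl peroxide (from tert-butyl hydroperoxide) in THF at −78 to 0 °C, the known oxidation of a lithium acetylide to its ynolate, giving lithium 2-(trimethylsilyl)ethynolate F5. i-Pr3SiOTf should silylate this on oxygen to give triisopropyl{[(trimethylsilyl)ethynyl]oxy}silane F6. MeLi·LiBr (THF, −78 → 0 °C) would then cleave the less hindered alkynyl–SiMe3 bond to lithium [(triisopropylsilyl)oxy]acetylide F7, and a buffered quench at −78 °C would give 16.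

Further compounds
F1 | step 8 | methyl 2-[8-(benzyloxy)-6-methyl-1-naphthoyl]-3-methoxybenzoate | COC(=O)c1cccc(OC)c1C(=O)c1cccc2cc(C)cc(OCc3ccccc3)c12
F2 | step 8 | methyl 2-[8-(benzyloxy)-2-hydroxy-6-methyl-1-naphthoyl]-3-methoxybenzoate | COC(=O)c1cccc(OC)c1C(=O)c1c(O)ccc2cc(C)cc(OCc3ccccc3)c12
F3 | step 11 | racemic 2-{2-[(tert-butyldimethylsilyl)oxy]ethyl}-7-methoxy-7'-methyl-3'-(triisopropylsilyloxy)spiro[isoindoline-1,2'-naphtho[1,8-bc]furan]-3-one | COc1cccc2c1C1(Oc3cc(C)cc4ccc(O[Si](C(C)C)(C(C)C)C(C)C)c1c34)N(CCO[Si](C)(C)C(C)(C)C)C2=O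
F4 | step 11 | (R)-2-{2-[(tert-butyldimethylsilyl)oxy]ethyl}-7-methoxy-7'-methyl-3'-(triisopropylsilyloxy)spiro[isoindoline-1,2'-naphtho[1,8-bc]furan]-3-one | COc1cccc2c1[C@]1(Oc3cc(C)cc4ccc(O[Si](C(C)C)(C(C)C)C(C)C)c1c34)N(CCO[Si](C)(C)C(C)(C)C)C2=O
F5 | step 7 | lithium 2-(trimethylsilyl)ethynolate | C[Si](C)(C)C#CO[Li]
F6 | step 7 | triisopropyl{[(trimethylsilyl)ethynyl]oxy}silane | C[Si](C)(C)C#CO[Si](C(C)C)(C(C)C)C(C)C
F7 | step 7 | lithium [(triisopropylsilyl)oxy]acetylide | [Li]C#CO[Si](C(C)C)(C(C)C)C(C)C
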